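**Retrosynthetic overview**
- The target is the trans-(3R,4R) lactone. C3 is epimerisable, so it is set last under thermodynamic control: C3–H is traced back to a C3-quaternary benzyl ester that loses both benzyl groups and CO2 in one hydrogenolysis–decarboxylation.
- The C3–CH2Ar bond (syringyl unit, as its O-benzyl bromide) and the ArCH2–C4 bond (veratryl unit, as an aryl Grignard) are made in one three-component coupling on an acceptor-activated cyclopropane.
- That cyclopropane-fused γ-lactone comes from (R)-epichlorohydrin and dibenzyl malonate in a single double annulation, which fixes C4 from the chiral pool.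
- Ring order: cyclopropane, then γ-lactone, in the same flask (step 1). The cyclopropane is then consumed as a strain-loaded electrophile, and both arenes are bought.

Assumption: (R)-epichlorohydrin of ≥99% ee is used, and each one-pot sequence without isolation of an intermediate is counted as one step.

**Step 1**
Reactants: 1 (R)-epichlorohydrin [(2R)-2-(chloromethyl)oxirane]; 2 dibenzyl malonate
Product: 6 benzyl (1R,5R)-2-oxo-3-oxabicyclo[3.1.0]hexane-1-carboxylate, via chlorohydrin alkoxide 3 (not isolated), via epoxy malonate 4 (not isolated), via hydroxymethylcyclopropane diester 5 (not isolated)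
Conditions: NaOCH2Ph (1.1 equiv, 1 M in BnOH), THF, 0 → 65 °C, 16 h (2: 1.2 equiv)
Reagents that add atoms: none
Why: Tandem epoxide opening / 3-exo-tet cyclopropanation / lactonisation (the benzyl-ester variant of the known diethyl malonate–epichlorohydrin annulation): the malonate anion opens 1 at the epoxide CH2 (3), the alkoxide displaces chloride to relocate the epoxide (4), the malonate carbanion closes the cyclopropane by SN2 attack with inversion at the epoxide CH (5), and the freed alkoxide lactonises onto the cis ester, so both rings form in one operation, C5 of 6 (later C4 of the target) is fixed as R from the chiral pool, and C1 follows from the obligatory cis fusion.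

**Step 2**
Reactants: 7 syringaldehyde (4-hydroxy-3,5-dimethoxybenzaldehyde)
Product: 9 [4-(benzyloxy)-3,5-dimethoxyphenyl]methanol, via O-benzylsyringaldehyde 8 (not isolated)
Conditions: BnBr (1.05 equiv), K2CO3, DMF, 60 °C; then MeOH, NaBH4, 0 °C
Reagents that add atoms: benzyl bromide, BrCc1ccccc1
Why: Williamson etherification of the acidic, flanked phenol followed in the same pot by NaBH4 reduction of the aldehyde; no stereocentre is formed.

**Step 3**
Reactants: 9 [4-(benzyloxy)-3,5-dimethoxyphenyl]methanol
Product: 10 2-(benzyloxy)-5-(bromomethyl)-1,3-dimethoxybenzene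
Conditions: PBr3 (0.4 equiv), CH2Cl2, 0 °C, 1 h
Reagents that add atoms: phosphorus tribromide, BrP(Br)Br
Why: PBr3 bromination of an electron-rich benzylic alcohol (SN2 on the phosphite ester) is fast at 0 °C and leaves the aryl benzyl ether intact; no stereocentre is formed.

**Step 4**
Reactants: 6 benzyl (1R,5R)-2-oxo-3-oxabicyclo[3.1.0]hexane-1-carboxylate; 11 4-bromo-1,2-dimethoxybenzene (4-bromoveratrole); 10 2-(benzyloxy)-5-(bromomethyl)-1,3-dimethoxybenzene
Product: 14 benzyl (3S,4R)-3-[4-(benzyloxy)-3,5-dimethoxybenzyl]-4-(3,4-dimethoxybenzyl)-2-oxotetrahydrofuran-3-carboxylate, via Grignard reagent 12 (not isolated), via magnesium enolate 13 (not isolated)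
Conditions: 11 (1.25 equiv), Mg, THF, 45 °C; add to 6, CuI (10 mol %), THF, −40 → −15 °C; then 10 (1.5 equiv), DMPU, Bu4NI (10 mol %), −15 → 45 °C
Reagents that add atoms: none
Why: Proposed new method: the arylcopper species from 12 and CuI attacks the unsubstituted cyclopropane CH2 of 6 in an SN2-type homoconjugate (homo-Michael) addition that releases ring strain and breaks only the doubly acceptor-activated C1–C6 bond, and the chelated magnesium enolate 13, loosened by DMPU, is then C-benzylated by 10 in the same flask (closest known chemistry: CuI-catalysed Grignard opening of the ethyl ester analogue of 6 with protic quench, and separate alkylation of 2-alkoxycarbonyl lactones); C4 (R) is carried over untouched from C5 of 6, and the quaternary C3 (benzyl expected anti to the C4 substituent) need not be controlled because it is erased in step 5.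

**Step 5**
Reactants: 14 benzyl (3S,4R)-3-[4-(benzyloxy)-3,5-dimethoxybenzyl]-4-(3,4-dimethoxybenzyl)-2-oxotetrahydrofuran-3-carboxylate
Product: 17 (3R,4R)-3-(4-hydroxy-3,5-dimethoxybenzyl)-4-(3,4-dimethoxybenzyl)dihydrofuran-2(3H)-one, via lactone acid 15 (not isolated), via cis lactone 16 (not isolated)
Conditions: H2 (1 atm), 10% Pd/C, EtOAc, rt; filter; xylene, 140 °C; then DBU (3 equiv), 100 °C; aq. HCl work-up
Reagents that add atoms: none
Why: Hydrogenolysis removes the benzyl ester and the aryl benzyl ether, the malonic-type acid 15 undergoes thermal decarboxylation through its enol to a C3-epimer mixture rich in the kinetically protonated cis lactone 16, and DBU-mediated enolisation equilibrates this to the more stable trans-(3R,4R) lactone 17 (thermodynamic control of C3, estimated ≥9:1, the residual 16 being separable and recyclable), while the non-acidic C4 centre cannot epimerise.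

**Compound list**
1 | (R)-epichlorohydrin, (2R)-2-(chloromethyl)oxirane | ClC[C@H]1CO1 | starting material
2 | dibenzyl malonate | O=C(CC(=O)OCc1ccccc1)OCc1ccccc1 | starting material
3 | dibenzyl 2-[(2R)-3-chloro-2-hydroxypropyl]malonate (present as its sodium alkoxide) | ClC[C@H](O)CC(C(=O)OCc1ccccc1)C(=O)OCc1ccccc1 | intermediate
4 | dibenzyl 2-{[(2R)-oxiran-2-yl]methyl}malonate | O=C(OCc1ccccc1)C(C[C@@H]1CO1)C(=O)OCc1ccccc1 | intermediate
5 | dibenzyl (2R)-2-(hydroxymethyl)cyclopropane-1,1-dicarboxylate (present as its sodium alkoxide) | OC[C@@H]1CC1(C(=O)OCc1ccccc1)C(=O)OCc1ccccc1 | intermediate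
6 | benzyl (1R,5R)-2-oxo-3-oxabicyclo[3.1.0]hexane-1-carboxylate (cis-fused cyclopropane–γ-lactone; same spatial arrangement as the known ethyl (1S,5R) ester) | O=C1OC[C@@H]2C[C@]12C(=O)OCc1ccccc1 | intermediate
7 | syringaldehyde, 4-hydroxy-3,5-dimethoxybenzaldehyde | COc1cc(C=O)cc(OC)c1O | starting material
8 | 4-(benzyloxy)-3,5-dimethoxybenzaldehyde | COc1cc(C=O)cc(OC)c1OCc1ccccc1 | intermediate
9 | [4-(benzyloxy)-3,5-dimethoxyphenyl]methanol | COc1cc(CO)cc(OC)c1OCc1ccccc1 | intermediate
10 | 2-(benzyloxy)-5-(bromomethyl)-1,3-dimethoxybenzene | COc1cc(CBr)cc(OC)c1OCc1ccccc1 | intermediate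
11 | 4-bromo-1,2-dimethoxybenzene | COc1ccc(Br)cc1OC | starting material
12 | (3,4-dimethoxyphenyl)magnesium bromide | COc1ccc([Mg]Br)cc1OC | intermediate
13 | bromomagnesium enolate of benzyl (4R)-4-(3,4-dimethoxybenzyl)-2-oxotetrahydrofuran-3-carboxylate | COc1ccc(C[C@H]2COC(O[Mg]Br)=C2C(=O)OCc2ccccc2)cc1OC | intermediate
14 | benzyl (3S,4R)-3-[4-(benzyloxy)-3,5-dimethoxybenzyl]-4-(3,4-dimethoxybenzyl)-2-oxotetrahydrofuran-3-carboxylate (benzyl group at C3 trans to the C4 substituent) | COc1ccc(C[C@H]2COC(=O)[C@]2(C(=O)OCc2ccccc2)Cc2cc(OC)c(OCc3ccccc3)c(OC)c2)cc1OC | intermediate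
15 | (3R,4R)-3-(4-hydroxy-3,5-dimethoxybenzyl)-4-(3,4-dimethoxybenzyl)-2-oxotetrahydrofuran-3-carboxylic acid | COc1ccc(C[C@H]2COC(=O)[C@]2(C(=O)O)Cc2cc(OC)c(O)c(OC)c2)cc1OC | intermediate
16 | (3S,4R)-3-(4-hydroxy-3,5-dimethoxybenzyl)-4-(3,4-dimethoxybenzyl)dihydrofuran-2(3H)-one (cis epimer) | COc1ccc(C[C@H]2COC(=O)[C@H]2Cc2cc(OC)c(O)c(OC)c2)cc1OC | intermediate
17 | (3R,4R)-3-(4-hydroxy-3,5-dimethoxybenzyl)-4-(3,4-dimethoxybenzyl)dihydrofuran-2(3H)-one (trans) | COc1ccc(C[C@H]2COC(=O)[C@@H]2Cc2cc(OC)c(O)c(OC)c2)cc1OC | target

**Totals**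
Total step count: 5.
Longest linear sequence: 4 steps (7 → 9 → 10 → 14 → 17); the epichlorohydrin branch is 3 steps (1 → 6 → 14 → 17).

**Three steps most likely to fail, with fallbacks**

Step 4 (highest risk). The copper-catalysed ring opening has precedent, but trapping the chelated magnesium enolate with a benzylic bromide in the same pot may be slow, and leftover 12 can couple with 10. Fallback: set out from 6 and run the CuI-catalysed opening with 12 alone, quenching with aqueous NH4Cl to isolate benzyl (3R,4R)-4-(3,4-dimethoxybenzyl)-2-oxotetrahydrofuran-3-carboxylate F1 (trans epimer major, C3 labile). This isolated malonate-type C–H acid is then alkylated with 10 as its caesium enolate (Cs2CO3, DMF, rt). The fallback comes back to the route at 14 at the cost of one extra step.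

Step 1. The benzyl-ester version of the double annulation may give a lower yield than diethyl malonate, and competing direct chloride displacement would lead to the enantiomer and erode ee. Fallback: set out from 2 and replace 1 by commercial (S)-glycidyl 3-nitrobenzenesulfonate under aprotic conditions (NaH, THF, 0 °C → rt, then 60 °C). The malonate now displaces the sulfonate directly, so the two C–C bonds form in the opposite order; because of that, the (S)-sulfonate gives the same (R)-epoxide 4, which closes to 5 and 6 as before. The fallback comes back to the route at 4 in the flask and hence at 6. New compounds on this way: none F0.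

Step 5. Epimerisation with DBU in the presence of the free phenol may be sluggish or incomplete, leaving too much 16. Fallback: set out from 14 and remove the benzyl ester by nucleophilic dealkylation–decarboxylation (Krapcho: LiCl, wet DMSO, 140 °C), which leaves the aryl benzyl ether in place. This gives the phenol-protected lactone as a C3-epimer mixture: the cis isomer (3S,4R)-3-[4-(benzyloxy)-3,5-dimethoxybenzyl]-4-(3,4-dimethoxybenzyl)dihydrofuran-2(3H)-one F2 and the trans isomer (3R,4R)-3-[4-(benzyloxy)-3,5-dimethoxybenzyl]-4-(3,4-dimethoxybenzyl)dihydrofuran-2(3H)-one F3. F2 is equilibrated to F3 with catalytic KOt-Bu in t-BuOH/THF, where no phenoxide interferes. F3 is then hydrogenolysed (H2, 10% Pd/C, EtOAc, rt), and the fallback comes back to the route at 17.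

**Further compounds**
F0 | step 1 | none | none
F1 | step 4 | benzyl (3R,4R)-4-(3,4-dimethoxybenzyl)-2-oxotetrahydrofuran-3-carboxylate | COc1ccc(C[C@H]2COC(=O)[C@@H]2C(=O)OCc2ccccc2)cc1OC
F2 | step 5 | (3S,4R)-3-[4-(benzyloxy)-3,5-dimethoxybenzyl]-4-(3,4-dimethoxybenzyl)dihydrofuran-2(3H)-one | COc1ccc(C[C@H]2COC(=O)[C@H]2Cc2cc(OC)c(OCc3ccccc3)c(OC)c2)cc1OC
F3 | step 5 | (3R,4R)-3-[4-(benzyloxy)-3,5-dimethoxybenzyl]-4-(3,4-dimethoxybenzyl)dihydrofuran-2(3H)-one | COc1ccc(C[C@H]2COC(=O)[C@@H]2Cc2cc(OC)c(OCc3ccccc3)c(OC)c2)cc1OC
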